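## Analysis of the target

The target 18 is an isoflavone: a 4H-chromen-4-one in which the benzo ring A is fused to the pyranone ring C, and ring B, a 3-hydroxy-4-methoxyphenyl group, sits on C3. Ring A carries a 3-methylbut-2-enyl (prenyl) ether on C7, and C2 carries only hydrogen and is bonded to the ring oxygen O1. There is no stereocentre, and the side-chain alkene has two identical methyl groups, so no configuration has to be controlled. The sensitive groups are three. The prenyl aryl ether is ionised or cyclised by Brønsted and Lewis acids, adds electrophiles and does not survive hydrogenolysis. The free 3'-phenol must stay distinct from the 7-oxygen. The pyranone is opened at C2 by hard nucleophiles and strong alkali. The difficulty is therefore not the skeleton but joining three simple parts without acid, hydrogenation or strong base, while one phenolic oxygen ends as an allylic ether and the other stays free. The strategy rests on the C2=C3 bond. C2 (H and O1) has the substitution pattern of the carbonyl carbon of a formate on the ring A phenol. C3 (ring B and the C4 carbonyl) has the pattern of an acyl-stabilised phosphorus ylide carbon. A Wittig olefination between the two inside one molecule closes ring C.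

## Retrosynthetic reasoning

**18 ⇒ 17.** The 3'-hydroxyl is revealed last. It is carried as the formate 17 because the ring closure delivers it in that form. An aryl formate is removed by very mild basic alcoholysis, which neither opens the pyranone at C2 nor touches the prenyl ether. The skeleton does not change.

**17 ⇒ 16 (key disconnection).** The C2=C3 double bond of ring C is cut in the Wittig sense. C2 becomes the carbonyl carbon of a formate on the ring A oxygen, and C3 becomes a ylide carbon that already carries ring B and the C4 ketone, which gives 16. Cutting here, and not at C3–C4 or O1–C2, means that every atom of ring C is in place before closure and C2 arrives at the correct oxidation level. The forward reaction needs only heat and expels the phosphorus as its oxide. It must make a weakly nucleophilic, fully substituted ylide carbon attack an ester carbonyl; the six-membered intramolecular geometry and the high electrophilicity of a formate are what allow this.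

**16 ⇒ 15 ⇒ 14.** The two formyl–oxygen bonds are cut to the diphenol 15, and the phenols are then masked as silyl ethers in 14. Formates cannot be present earlier, because the reactive ylide 13 would attack them; silyl ethers pass through ylide chemistry untouched. Both phenols are treated alike, so they never have to be told apart at this stage.

**14 ⇒ 13 + 6.** The C3–C4 bond between ylide carbon and ketone is cut. This divides the molecule at its centre into the ring A acid chloride 6 and the ring B benzylidene ylide 13, made in the flask from salt 12. Acylation of a ylide is the most direct entry to a keto ylide, and it is the only fragment-joining C–C bond formation of the route.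

**12 ⇒ 10 + 11, then 10 ⇒ 9 ⇒ 8 ⇒ 7.** The C–P bond is cut to benzylic bromide 10 and phosphine 11. The bromide goes back through alcohol 9 and silylated aldehyde 8 to 7, which already has the complete oxygen pattern of ring B.

**6 ⇒ 5 ⇒ 4 ⇒ 3 ⇒ 1 + 2.** The acid chloride 6 is taken back to the silyl ester 5, because that conversion releases no free mineral acid, which the prenyl ether would not tolerate. Compound 5 comes from acid 4 by double silylation, and 4 from ester 3 by hydrolysis. Ester 3 comes from 1 and two equivalents of 2: the carboxyl and the 4-oxygen are alkylated while the hydrogen-bonded 2-hydroxyl is left free. The prenyl ether is thus installed in the first step and carried through every later one.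

## Alternatives that were turned down

**Alternative 1:** Ring C is cut at C4–C4a and O1–C2, and ring A is taken back to a non-aromatic six-membered ring, so that the dihydrochromenone A1 is the key intermediate.
- Forward key step: the kinetic enolate of the vinylogous ester A2, formed with LiN(i-Pr)2 at the carbon that becomes C4a, is acylated by the acid chloride A3. On acidification with CF3CO2H the enolised ring A oxygen adds to the methoxy-bearing carbon and methoxide leaves, which closes the pyranone. Dehydrogenation of ring A, hydrogenolysis of both benzyl ethers to the diphenol A4 and prenylation of the 7-oxygen would finish the synthesis.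
- For it: two ring C bonds form in one operation from cheap non-aromatic material, the C-acylation of such enolates is dependable, and no phosphorus waste is made. On the strength of the central C–C bond formation it is at least equal to the chosen route.
- Against it: CF3CO2H and hydrogenolysis both exclude a prenyl ether, so the prenyl group must go on last, onto A4, which has two free phenols. The 7-hydroxyl is the more acidic, so selectivity is plausible but not secured by structure. The aromatisation needs an oxidant in the presence of an electron-rich benzyl ether. Three operations follow the key step, against one in the chosen route, and A3 itself needs several steps.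
- Comparison: the chosen strategy offers a prenyl ether that is never exposed to acid, oxidant or hydrogen and an end-game without a regiochemical question.

**Alternative 2:** Ring C is cut at C3–C4 and O1–C2, which leads back to the salicylaldehyde A6 and the silyl arylalkyne A7. Their union gives the 2-silylchromone A5.
- Forward key step: with [RhCl(cod)]2, a cyclopentadiene ligand and Cu(OAc)2 as oxidant, the aldehyde C–H bond adds across the alkyne and the phenol oxygen closes onto the silyl-bearing carbon. Fluoride would then remove the C2 silyl group and the silyl ether together.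
- For it: it is much the shortest plan, perhaps five or six steps overall against thirteen here. It is fully convergent, and its final fluoride step is harmless to the prenyl ether. On step economy it is clearly stronger.
- Against it: the regiochemistry depends entirely on the silyl group overriding the aryl group in the insertion step, and aryl alkynes in such annulations tend to place the aryl group next to oxygen. The prenyl ether is both an alkene and an allyl ether, and it would be heated with an acyl rhodium hydride and a copper oxidant, so hydroacylation, double-bond migration and deallylation are all open.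
- Comparison: the chosen strategy fixes the regiochemistry by connectivity, since ring B is already bonded to the ylide carbon, and it closes the ring in a neutral, metal-free medium.

**Alternative 3:** Ring C is cut at C3–C4, O1–C2 and O1–C8a, with ring A drawn from a difluoroarene. The key intermediate is the 7-fluoroisoflavone A8.
- Forward key step: in one flask the enamine A10 is acylated at its β-carbon by the acid chloride A9, aqueous K2CO3 exchanges the amine on C2 for oxygen, and the resulting enolate oxygen displaces the ortho fluorine. The 7-fluorine, para to the carbonyl, would then be displaced by the alkoxide A11, and the benzyl ether removed.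
- For it: three bonds form in one pot from very cheap pieces, ring A needs no phenol protection, and the count is about half that of the chosen route. On step economy and convergence it is stronger.
- Against it: the prenyloxy group must enter by attack of an alkoxide on a finished chromone, whose C2 is itself an acceptor for alkoxides, so ring opening competes. Once the prenyl ether is in place the benzyl group can be removed neither by hydrogenolysis nor by Lewis acid, so it would have to come off first and the substitution be run on a phenoxide. The two fluorines of A9 must also be distinguished.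
- Comparison: the chosen strategy never places a strong nucleophile or base on the pyranone and never has to introduce the prenyl group late.

Key step: step 12

## Route

Remark on the chemistry: formate 16 is expected to be hydrolytically labile and may begin to cyclise below reflux, so it is taken as the dried crude extract straight into step 12.

Step 1
Reactants: 1 2,4-dihydroxybenzoic acid; 2 prenyl bromide (1-bromo-3-methylbut-2-ene)
Product: 3 3-methylbut-2-en-1-yl 2-hydroxy-4-[(3-methylbut-2-en-1-yl)oxy]benzoate
Conditions: 2 (2.1 equiv), K2CO3 (2.2 equiv), acetone, 56 °C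
Reagents that add atoms: none
Why: Carboxylate O-alkylation and Williamson etherification by SN2 displacement of bromide; K2CO3 ionises the acid and the 4-hydroxyl (para to the carboxyl, the more acidic phenol), while the 2-hydroxyl is held in a hydrogen bond to the carbonyl and should stay free.

Step 2
Reactants: 3 3-methylbut-2-en-1-yl 2-hydroxy-4-[(3-methylbut-2-en-1-yl)oxy]benzoate
Product: 4 2-hydroxy-4-[(3-methylbut-2-en-1-yl)oxy]benzoic acid
Conditions: NaOH (3 equiv), MeOH/H2O 3:1, 60 °C; then 1 M HCl to pH 3, 0 °C, immediate extraction
Reagents that add atoms: sodium hydroxide, [Na+].[OH-] (its oxygen ends in the carboxyl group)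
Why: Saponification of the allylic ester by acyl–oxygen cleavage; the aryl prenyl ether is inert to hydroxide, and the brief cold acidification is too mild to ionise the allylic ether or to decarboxylate the acid.

Step 3
Reactants: 4 2-hydroxy-4-[(3-methylbut-2-en-1-yl)oxy]benzoic acid
Product: 5 tert-butyldimethylsilyl 2-[(tert-butyldimethylsilyl)oxy]-4-[(3-methylbut-2-en-1-yl)oxy]benzoate
Conditions: TBSCl (2.4 equiv), imidazole (5 equiv), DMF, rt; pentane extraction
Reagents that add atoms: tert-butyldimethylsilyl chloride, CC(C)(C)[Si](C)(C)Cl
Why: Imidazole-promoted silylation of the carboxylic acid and the phenol in one operation; the silyl ester is the handle for step 4 and the aryl silyl ether masks the ortho oxygen during the ylide chemistry.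

Step 4
Reactants: 5 tert-butyldimethylsilyl 2-[(tert-butyldimethylsilyl)oxy]-4-[(3-methylbut-2-en-1-yl)oxy]benzoate
Product: 6 2-[(tert-butyldimethylsilyl)oxy]-4-[(3-methylbut-2-en-1-yl)oxy]benzoyl chloride
Conditions: (COCl)2 (1.2 equiv), DMF (cat.), CH2Cl2, 0 °C to rt; evaporation under high vacuum, used crude
Reagents that add atoms: oxalyl chloride, ClC(=O)C(Cl)=O
Why: Direct conversion of a silyl ester into the acid chloride by the Vilsmeier-type chloroiminium species; the by-products are TBSCl, CO and CO2, so no free HCl is formed and the prenyl ether and the aryl silyl ether should survive.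

Step 5
Reactants: 7 isovanillin (3-hydroxy-4-methoxybenzaldehyde)
Product: 8 3-[(tert-butyldimethylsilyl)oxy]-4-methoxybenzaldehyde
Conditions: TBSCl (1.1 equiv), imidazole (2 equiv), CH2Cl2, rt
Reagents that add atoms: tert-butyldimethylsilyl chloride, CC(C)(C)[Si](C)(C)Cl
Why: Standard silylation of a phenol; the aldehyde does not take part.

Step 6
Reactants: 8 3-[(tert-butyldimethylsilyl)oxy]-4-methoxybenzaldehyde
Product: 9 {3-[(tert-butyldimethylsilyl)oxy]-4-methoxyphenyl}methanol
Conditions: NaBH4, THF/MeOH, 0 °C, short reaction time
Reagents that add atoms: none
Why: Hydride reduction of the aryl aldehyde to the benzylic alcohol; low temperature and a short contact time keep the aryl silyl ether intact.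

Step 7
Reactants: 9 {3-[(tert-butyldimethylsilyl)oxy]-4-methoxyphenyl}methanol
Product: 10 tert-butyl[5-(bromomethyl)-2-methoxyphenoxy]dimethylsilane
Conditions: PBr3 (0.4 equiv), CH2Cl2, 0 °C
Reagents that add atoms: phosphorus tribromide, BrP(Br)Br
Why: Bromination of an electron-rich benzylic alcohol through its phosphite ester with SN2 attack by bromide; at 0 °C the aryl silyl ether should tolerate the reagent.

Step 8
Reactants: 10 tert-butyl[5-(bromomethyl)-2-methoxyphenoxy]dimethylsilane; 11 triphenylphosphine
Product: 12 ({3-[(tert-butyldimethylsilyl)oxy]-4-methoxyphenyl}methyl)triphenylphosphonium bromide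
Conditions: 11 (1.05 equiv), toluene, 90 °C; salt filtered off
Reagents that add atoms: none
Why: SN2 quaternisation of the phosphine by the benzylic bromide; the salt should precipitate from toluene and need no chromatography.

Step 9
Reactants: 12 ({3-[(tert-butyldimethylsilyl)oxy]-4-methoxyphenyl}methyl)triphenylphosphonium bromide; 6 2-[(tert-butyldimethylsilyl)oxy]-4-[(3-methylbut-2-en-1-yl)oxy]benzoyl chloride
Product: 14 2-{3-[(tert-butyldimethylsilyl)oxy]-4-methoxyphenyl}-1-{2-[(tert-butyldimethylsilyl)oxy]-4-[(3-methylbut-2-en-1-yl)oxy]phenyl}-2-(triphenylphosphoranylidene)ethan-1-one, via benzylidene ylide 13 (not isolated)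
Conditions: 12 (2.1 equiv), NaN(SiMe3)2 (2.1 equiv), THF, 0 °C; then 6 (1.0 equiv), −78 °C to rt; phosphonium chloride filtered off for reuse
Reagents that add atoms: none
Why: C-Acylation of a phosphorus ylide by an acid chloride: 13 adds to 6, and the β-ketophosphonium chloride so formed, far more acidic than 12, is deprotonated by the second equivalent of 13 (transylidation) to give the acyl-stabilised ylide 14. The silyl ethers on both rings keep the phenol oxygens from competing for the acid chloride.

Step 10
Reactants: 14 2-{3-[(tert-butyldimethylsilyl)oxy]-4-methoxyphenyl}-1-{2-[(tert-butyldimethylsilyl)oxy]-4-[(3-methylbut-2-en-1-yl)oxy]phenyl}-2-(triphenylphosphoranylidene)ethan-1-one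
Product: 15 1-{2-hydroxy-4-[(3-methylbut-2-en-1-yl)oxy]phenyl}-2-(3-hydroxy-4-methoxyphenyl)-2-(triphenylphosphoranylidene)ethan-1-one
Conditions: Bu4NF (2.2 equiv), THF, 0 °C; aq NH4Cl
Reagents that add atoms: none
Why: Fluoride cleaves both aryl silyl ethers (strong Si–F bond, phenoxide leaving groups); the stabilised ylide is inert to fluoride, and ammonium ion is acidic enough to protonate the phenoxides but not the ylide carbon.

Step 11
Reactants: 15 1-{2-hydroxy-4-[(3-methylbut-2-en-1-yl)oxy]phenyl}-2-(3-hydroxy-4-methoxyphenyl)-2-(triphenylphosphoranylidene)ethan-1-one
Product: 16 2-{2-[3-(formyloxy)-4-methoxyphenyl]-2-(triphenylphosphoranylidene)acetyl}-5-[(3-methylbut-2-en-1-yl)oxy]phenyl formate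
Conditions: HCO2Ac (3 equiv), pyridine (4 equiv), CH2Cl2, −20 to 0 °C; cold aq NaHCO3 wash, dried, used crude
Reagents that add atoms: acetic formic anhydride, CC(=O)OC=O
Why: O-Formylation of phenols by the mixed formic acetic anhydride under pyridine catalysis; the formyl carbonyl is the less hindered and more electrophilic one, so formyl and not acetyl should be transferred. Any formylation of the enolate-like ylide oxygen is reversed by the hydrogencarbonate wash, and the fully substituted ylide carbon cannot be acylated productively.

Step 12
Reactants: 16 2-{2-[3-(formyloxy)-4-methoxyphenyl]-2-(triphenylphosphoranylidene)acetyl}-5-[(3-methylbut-2-en-1-yl)oxy]phenyl formate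
Product: 17 2-methoxy-5-{7-[(3-methylbut-2-en-1-yl)oxy]-4-oxo-4H-chromen-3-yl}phenyl formate
Conditions: dry toluene (0.01 M), 110 °C, N2
Reagents that add atoms: none
Why: The carbon of the acyl-stabilised ylide adds to the carbonyl carbon of the neighbouring aryl formate, the betaine closes to an oxaphosphetane, and this collapses with loss of triphenylphosphine oxide to the C2=C3 enol ether bond (intramolecular Wittig olefination of an ester carbonyl). The closest known reaction type is the thermal cyclisation of ortho-acyloxyphenacylidene triphenylphosphoranes to chromones; here the ester is a formate, which leaves hydrogen on C2, and the ylide carbon carries ring B, which places the aryl group on C3. Ring C closes in a 6-exo-trig mode (6-enolendo-exo-trig if the ylide is viewed as its enolate form): the nucleophilic carbon attacks a trigonal carbonyl carbon whose C=O bond lies outside the ring O1–C2–C3–C4–C4a–C8a. No stereocentre is formed, and the new double bond lies inside the six-membered ring, so its geometry is fixed. The step needs the ylide to choose the ring A formate over the ring B formate and over a second molecule. The ring B formate sits meta to the carbon that bears the ylide and cannot be reached without bridging the benzene ring, and the doubly stabilised ylide is too weak a nucleophile to attack an ester intermolecularly at this dilution. A formate is the most electrophilic carboxylic ester, which should offset the low nucleophilicity and the crowding of the disubstituted ylide carbon. The medium is neutral and free of oxidants and metals, so the prenyl ether and the second formate should pass through unchanged.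

Step 13
Reactants: 17 2-methoxy-5-{7-[(3-methylbut-2-en-1-yl)oxy]-4-oxo-4H-chromen-3-yl}phenyl formate
Product: 18 3-(3-hydroxy-4-methoxyphenyl)-7-[(3-methylbut-2-en-1-yl)oxy]-4H-chromen-4-one
Conditions: NaHCO3 (0.2 equiv), MeOH, rt
Reagents that add atoms: none
Why: Base-catalysed transesterification of an aryl formate, the most labile of the aryl esters, with methanol; hydrogencarbonate is too weak to open the pyranone at C2 or to affect the prenyl ether.

## Compound list

1 | 2,4-dihydroxybenzoic acid | OC(=O)c1ccc(O)cc1O | starting material
2 | prenyl bromide (1-bromo-3-methylbut-2-ene) | CC(C)=CCBr | starting material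
3 | 3-methylbut-2-en-1-yl 2-hydroxy-4-[(3-methylbut-2-en-1-yl)oxy]benzoate | CC(C)=CCOC(=O)c1ccc(OCC=C(C)C)cc1O | intermediate
4 | 2-hydroxy-4-[(3-methylbut-2-en-1-yl)oxy]benzoic acid | OC(=O)c1ccc(OCC=C(C)C)cc1O | intermediate
5 | tert-butyldimethylsilyl 2-[(tert-butyldimethylsilyl)oxy]-4-[(3-methylbut-2-en-1-yl)oxy]benzoate | CC(C)=CCOc1ccc(C(=O)O[Si](C)(C)C(C)(C)C)c(O[Si](C)(C)C(C)(C)C)c1 | intermediate
6 | 2-[(tert-butyldimethylsilyl)oxy]-4-[(3-methylbut-2-en-1-yl)oxy]benzoyl chloride | CC(C)=CCOc1ccc(C(Cl)=O)c(O[Si](C)(C)C(C)(C)C)c1 | intermediate
7 | isovanillin (3-hydroxy-4-methoxybenzaldehyde) | COc1ccc(C=O)cc1O | starting material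
8 | 3-[(tert-butyldimethylsilyl)oxy]-4-methoxybenzaldehyde | COc1ccc(C=O)cc1O[Si](C)(C)C(C)(C)C | intermediate
9 | {3-[(tert-butyldimethylsilyl)oxy]-4-methoxyphenyl}methanol | COc1ccc(CO)cc1O[Si](C)(C)C(C)(C)C | intermediate
10 | tert-butyl[5-(bromomethyl)-2-methoxyphenoxy]dimethylsilane | COc1ccc(CBr)cc1O[Si](C)(C)C(C)(C)C | intermediate
11 | triphenylphosphine | c1ccc(cc1)P(c1ccccc1)c1ccccc1 | starting material
12 | ({3-[(tert-butyldimethylsilyl)oxy]-4-methoxyphenyl}methyl)triphenylphosphonium bromide | COc1ccc(C[P+](c2ccccc2)(c2ccccc2)c2ccccc2)cc1O[Si](C)(C)C(C)(C)C.[Br-] | intermediate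
13 | ({3-[(tert-butyldimethylsilyl)oxy]-4-methoxyphenyl}methylidene)triphenylphosphorane | COc1ccc(C=P(c2ccccc2)(c2ccccc2)c2ccccc2)cc1O[Si](C)(C)C(C)(C)C | intermediate
14 | 2-{3-[(tert-butyldimethylsilyl)oxy]-4-methoxyphenyl}-1-{2-[(tert-butyldimethylsilyl)oxy]-4-[(3-methylbut-2-en-1-yl)oxy]phenyl}-2-(triphenylphosphoranylidene)ethan-1-one | COc1ccc(cc1O[Si](C)(C)C(C)(C)C)C(C(=O)c1ccc(OCC=C(C)C)cc1O[Si](C)(C)C(C)(C)C)=P(c1ccccc1)(c1ccccc1)c1ccccc1 | intermediate
15 | 1-{2-hydroxy-4-[(3-methylbut-2-en-1-yl)oxy]phenyl}-2-(3-hydroxy-4-methoxyphenyl)-2-(triphenylphosphoranylidene)ethan-1-one | COc1ccc(cc1O)C(C(=O)c1ccc(OCC=C(C)C)cc1O)=P(c1ccccc1)(c1ccccc1)c1ccccc1 | intermediate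
16 | 2-{2-[3-(formyloxy)-4-methoxyphenyl]-2-(triphenylphosphoranylidene)acetyl}-5-[(3-methylbut-2-en-1-yl)oxy]phenyl formate | O=COc1cc(OCC=C(C)C)ccc1C(=O)C(=P(c1ccccc1)(c1ccccc1)c1ccccc1)c1ccc(OC)c(OC=O)c1 | intermediate
17 | 2-methoxy-5-{7-[(3-methylbut-2-en-1-yl)oxy]-4-oxo-4H-chromen-3-yl}phenyl formate | COc1ccc(cc1OC=O)-c1coc2cc(OCC=C(C)C)ccc2c1=O | intermediate
18 | 3-(3-hydroxy-4-methoxyphenyl)-7-[(3-methylbut-2-en-1-yl)oxy]-4H-chromen-4-one | COc1ccc(-c2coc3cc(OCC=C(C)C)ccc3c2=O)cc1O | target

## Step count and least certain steps

Total: 13 steps. Longest linear sequence: 9 steps (steps 1–4 then 9–13, or steps 5–8 then 9–13).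

**Step 12 (key step).** Two processes may defeat the ring closure. The first is loss of the formyl group before olefination, by base-induced decarbonylation of the aryl formate (the ylide itself is a weak base) or by formyl transfer to traces of water. The second is simple lack of reactivity, since the ylide carbon is doubly stabilised and fully substituted. The fallback abandons the Wittig closure for the classical deoxybenzoin annulation. It sets out from 15 and comes back at 18. Compound 15 is dissolved in acetic acid/THF, where it is protonated to the β-ketophosphonium acetate, and zinc dust cleaves the C–P bond reductively to give 2-(3-hydroxy-4-methoxyphenyl)-1-{2-hydroxy-4-[(3-methylbut-2-en-1-yl)oxy]phenyl}ethan-1-one F1. F1 is then condensed with N,N-dimethylformamide dimethyl acetal in THF at 60 °C; the enaminone should close through the ortho phenol with loss of dimethylamine and give 18 directly. The temperature is kept moderate so that the acetal does not methylate the 3'-phenol.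

**Step 11.** Formylation of the ring A phenol may stay incomplete, because that hydroxyl is strongly hydrogen-bonded to the enolate-like ylide carbonyl. Acetyl transfer from the mixed anhydride may compete, and the ortho formate may be hydrolysed again during work-up. The fallback no longer formylates a neutral phenol. It sets out from 14 and comes back at 16. Both silyl ethers of 14 are cleaved with Bu4NF in THF at −20 °C and the phenoxides are not protonated. The resulting bis(tetrabutylammonium) 2-methoxy-5-[2-oxo-2-{2-oxido-4-[(3-methylbut-2-en-1-yl)oxy]phenyl}-1-(triphenylphosphoranylidene)ethyl]phenolate F2 is trapped in the same flask with acetic formic anhydride. The free phenoxide is a far better nucleophile than the chelated phenol, and there is no aqueous step between desilylation and formylation. The mixture is filtered through a short pad and the solvent is changed to toluene for step 12.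

**Step 9.** Half of ylide 13 is necessarily used up as base. The ortho silyloxy group shields the acid chloride, so C-acylation may become slow enough for silyl transfer or chloride-induced desilylation and self-condensation of 6 to compete. The fallback uses a lactone-type acyl donor that needs neither acid chloride nor ring A silyl group. It sets out from 1 and comes back at 15.
- Compound 1 is converted with acetone, (CF3CO)2O and CF3CO2H into 7-hydroxy-2,2-dimethyl-4H-1,3-benzodioxin-4-one F3.
- F3 is alkylated with 2 (K2CO3, acetone) to 2,2-dimethyl-7-[(3-methylbut-2-en-1-yl)oxy]-4H-1,3-benzodioxin-4-one F4.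
- Ylide 13, generated as in step 9, attacks the ring carbonyl of F4 in THF (0 °C to reflux). The ring opens with loss of acetone, and the liberated ring A phenoxide serves as the internal base. This should give 2-{3-[(tert-butyldimethylsilyl)oxy]-4-methoxyphenyl}-1-{2-hydroxy-4-[(3-methylbut-2-en-1-yl)oxy]phenyl}-2-(triphenylphosphoranylidene)ethan-1-one F5.
- Bu4NF then removes the remaining silyl ether to give 15.

This path also bypasses steps 2 to 4.

**Step 1.** With two equivalents of an allylic bromide, alkylation may spill over to the 2-oxygen, or onto ring carbon through the ambident resorcinol-type phenoxide. The fallback replaces phenoxide alkylation by a Mitsunobu etherification. It sets out from 1 and comes back at 4. Fischer esterification of 1 (MeOH, H2SO4, reflux) gives methyl 2,4-dihydroxybenzoate F6. The more acidic 4-hydroxyl of F6 is etherified with 3-methylbut-2-en-1-ol, 11 and diisopropyl azodicarboxylate in THF to methyl 2-hydroxy-4-[(3-methylbut-2-en-1-yl)oxy]benzoate F7. Saponification of F7 as in step 2 gives 4.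

## Further compounds

F1 | step 12 | 2-(3-hydroxy-4-methoxyphenyl)-1-{2-hydroxy-4-[(3-methylbut-2-en-1-yl)oxy]phenyl}ethan-1-one | COc1ccc(CC(=O)c2ccc(OCC=C(C)C)cc2O)cc1O
F2 | step 11 | bis(tetrabutylammonium) 2-methoxy-5-[2-oxo-2-{2-oxido-4-[(3-methylbut-2-en-1-yl)oxy]phenyl}-1-(triphenylphosphoranylidene)ethyl]phenolate | COc1ccc(cc1[O-])C(C(=O)c1ccc(OCC=C(C)C)cc1[O-])=P(c1ccccc1)(c1ccccc1)c1ccccc1.CCCC[N+](CCCC)(CCCC)CCCC.CCCC[N+](CCCC)(CCCC)CCCC
F3 | step 9 | 7-hydroxy-2,2-dimethyl-4H-1,3-benzodioxin-4-one | CC1(C)OC(=O)c2ccc(O)cc2O1
F4 | step 9 | 2,2-dimethyl-7-[(3-methylbut-2-en-1-yl)oxy]-4H-1,3-benzodioxin-4-one | CC1(C)OC(=O)c2ccc(OCC=C(C)C)cc2O1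
F5 | step 9 | 2-{3-[(tert-butyldimethylsilyl)oxy]-4-methoxyphenyl}-1-{2-hydroxy-4-[(3-methylbut-2-en-1-yl)oxy]phenyl}-2-(triphenylphosphoranylidene)ethan-1-one | COc1ccc(cc1O[Si](C)(C)C(C)(C)C)C(C(=O)c1ccc(OCC=C(C)C)cc1O)=P(c1ccccc1)(c1ccccc1)c1ccccc1
F6 | step 1 | methyl 2,4-dihydroxybenzoate | COC(=O)c1ccc(O)cc1O
F7 | step 1 | methyl 2-hydroxy-4-[(3-methylbut-2-en-1-yl)oxy]benzoate | COC(=O)c1ccc(OCC=C(C)C)cc1O
A1 | alternative 1 | 7-(benzyloxy)-3-[3-(benzyloxy)-4-methoxyphenyl]-5,6-dihydro-4H-chromen-4-one | COc1ccc(cc1OCc1ccccc1)C1=COC2=C(CCC(OCc3ccccc3)=C2)C1=O
A2 | alternative 1 | 3-(benzyloxy)cyclohex-2-en-1-one | O=C1C=C(OCc2ccccc2)CCC1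
A3 | alternative 1 | (2E)-2-[3-(benzyloxy)-4-methoxyphenyl]-3-methoxyprop-2-enoyl chloride | CO/C=C(\c1ccc(OC)c(OCc2ccccc2)c1)C(Cl)=O
A4 | alternative 1 | 7-hydroxy-3-(3-hydroxy-4-methoxyphenyl)-4H-chromen-4-one | COc1ccc(cc1O)-c1coc2cc(O)ccc2c1=O
A5 | alternative 2 | 3-[4-methoxy-3-(triisopropylsilyloxy)phenyl]-7-(3-methylbut-2-enyloxy)-2-(trimethylsilyl)-4H-chromen-4-one | COc1ccc(cc1O[Si](C(C)C)(C(C)C)C(C)C)-c1c([Si](C)(C)C)oc2cc(OCC=C(C)C)ccc2c1=O
A6 | alternative 2 | 2-hydroxy-4-[(3-methylbut-2-en-1-yl)oxy]benzaldehyde | O=Cc1ccc(OCC=C(C)C)cc1O
A7 | alternative 2 | {[4-methoxy-3-(triisopropylsilyloxy)phenyl]ethynyl}trimethylsilane | COc1ccc(C#C[Si](C)(C)C)cc1O[Si](C(C)C)(C(C)C)C(C)C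
A8 | alternative 3 | 3-[3-(benzyloxy)-4-methoxyphenyl]-7-fluoro-4H-chromen-4-one | COc1ccc(cc1OCc1ccccc1)-c1coc2cc(F)ccc2c1=O
A9 | alternative 3 | 2,4-difluorobenzoyl chloride | O=C(Cl)c1ccc(F)cc1F
A10 | alternative 3 | 4-{(E)-2-[3-(benzyloxy)-4-methoxyphenyl]ethenyl}morpholine | COc1ccc(/C=C/N2CCOCC2)cc1OCc1ccccc1
A11 | alternative 3 | sodium 3-methylbut-2-en-1-olate | CC(C)=CC[O-].[Na+]
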